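## Retrosynthetic overview
1. The last C–O events are the C7 angelate ester and the oxidation of a C1 carbinol to the enone.
2. The pivotal bond is C7–O. A hydroxyl-directed epoxidation of a C8 allylic alcohol relays C8 to C7 and stores a latent C6 radical. The C8 isobutyrate goes on in the same flask.
3. The seven-membered ring forms last. C5–C6 is made by a new Cp2TiCl-catalysed epoxide/N-sulfonylhydrazone cyclisation, and the C5=N handle leaves as N2.
4. The cyclobutane and the six-membered ring form first and together, by an intramolecular vinylketene/alkene [2+2]. The C1–O stereocentre sets the face.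
5. The acyclic C15 acid comes from three molecules of prenal through two asymmetric vinylogous Mukaiyama aldol reactions, which make the C8–O and C1–O carbinols.

Atom labels (longipinane numbering):
- C1 is the ring C=O and C2=C3 is the enone alkene (CH3 on C3).
- C4 and C11 are the cyclobutane CH next to C3 and C1. C5 is the cyclobutane CH next to C6.
- C6 is CMe2, C7 is CH–OAng, C8 is CH–OiBu and C9 is CH2.
- C10 is the quaternary cyclobutane C–CH3.

Assumption: the oxazaborolidinone made from N-tosyl-D-tryptophan leaves the Si face of a bound enal open. If the sense is the reverse, the L-derived promoter is used in steps 2 and 4.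

## Route

Step 1
Reactants: 1 3-methylbut-2-enal (prenal)
Product: 2 (E)-tert-butyl(dimethyl)[(3-methylbuta-1,3-dien-1-yl)oxy]silane
Conditions: TBSOTf, Et3N, Et2O, 0 °C
Reagents that add atoms: tert-butyldimethylsilyl triflate, CC(C)(C)[Si](C)(C)OS(=O)(=O)C(F)(F)F
Why: O-silylation of the extended enolate (soft enolisation: TBSOTf activates the carbonyl and Et3N removes a γ-methyl proton) gives the dienol silyl ether; no stereocentre is formed.

Step 2
Reactants: 1 prenal; 2 dienol silyl ether
Product: 3 (2E,5S)-5-hydroxy-3,7-dimethylocta-2,6-dienal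
Conditions: preformed B-phenyl oxazaborolidinone from N-tosyl-D-tryptophan (1 equiv), iPrOH, EtCN, −78 °C, 1 in excess
Reagents that add atoms: none
Why: Asymmetric vinylogous Mukaiyama aldol reaction of an aldehyde-derived dienolate: the chiral boron Lewis acid binds 1 and its indole covers the Re face, so the γ-carbon of 2 attacks the Si face and sets the future C8 as S, while the s-trans diene delivers the E-enal and iPrOH takes up the silyl group.

Step 3
Reactants: 3 hydroxy enal
Product: 4 (2E,5S)-3,7-dimethyl-5-(triethylsilyloxy)octa-2,6-dienal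
Conditions: TESCl, imidazole, CH2Cl2, 0 °C
Reagents that add atoms: chlorotriethylsilane, CC[Si](Cl)(CC)CC
Why: Standard silyl ether formation masks the C8 hydroxyl with a group that can later be removed beside a TBS ether; the stereocentre is untouched.

Step 4
Reactants: 4 TES-protected enal; 2 dienol silyl ether
Product: 5 (2E,5S,6E,9S)-5-hydroxy-3,7,11-trimethyl-9-(triethylsilyloxy)dodeca-2,6,10-trienal
Conditions: preformed B-phenyl oxazaborolidinone from N-tosyl-D-tryptophan (1 equiv), iPrOH, EtCN, −78 °C
Reagents that add atoms: none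
Why: Second asymmetric vinylogous Mukaiyama aldol reaction under reagent control: Si-face attack on the bound enal sets the future C1 carbinol as S (the remote C8 centre has no say) and again gives the E-enal.

Step 5
Reactants: 5 hydroxy trienal
Product: 6 (2E,5S,6E,9S)-5-(tert-butyldimethylsilyloxy)-3,7,11-trimethyl-9-(triethylsilyloxy)dodeca-2,6,10-trienal
Conditions: TBSCl, imidazole, DMF, rt
Reagents that add atoms: tert-butylchlorodimethylsilane, CC(C)(C)[Si](C)(C)Cl
Why: Standard silylation gives a bulky robust ether at C1 that steers the cycloaddition and outlasts the TES group; no stereocentre changes.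

Step 6
Reactants: 6 bis-silyl trienal
Product: 7 (2E,5S,6E,9S)-5-(tert-butyldimethylsilyloxy)-3,7,11-trimethyl-9-(triethylsilyloxy)dodeca-2,6,10-trienoic acid
Conditions: NaClO2, NaH2PO4, 2-methylbut-2-ene, tBuOH/H2O, 0 °C
Reagents that add atoms: sodium chlorite, [Na+].[O-]Cl=O
Why: Pinnick oxidation turns the enal into the acid without touching alkenes, silyl ethers or stereocentres because the scavenger traps HOCl.

Step 7
Reactants: 7 trienoic acid
Product: 11 (1R,4S,5R,7R)-4-(tert-butyldimethylsilyloxy)-7-[(2S)-2-hydroxy-4-methylpent-3-en-1-yl]-7-methyl-2-methylidenebicyclo[3.1.1]heptan-6-one, via acid chloride 8 (not isolated), via vinylketene 9 (not isolated), via TES-protected cycloadduct 10 (not isolated)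
Conditions: Me2C=C(Cl)NMe2, CH2Cl2, 0 °C; slow addition to Et3N, PhMe, 110 °C; then PPTS, MeOH, 0 °C
Reagents that add atoms: none
Why: Intramolecular [2+2] cycloaddition of a vinylketene to a trisubstituted alkene (neutral acid chloride formation, dehydrochlorination at the C3 methyl group): the ketene carbonyl carbon bonds to the less substituted alkene carbon to give the bicyclo[3.1.1]heptan-6-one, A(1,3) strain holds the C1–H bond next to the cis methyl group so the ketene arm adds anti to OTBS and fixes C4, C10 and C11, the E-alkene places the C9 arm over the new carbonyl, and PPTS/MeOH then cleaves only the TES ether.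

Step 8
Reactants: 11 bicyclic hydroxy ketone; 12 isobutyric anhydride
Product: 14 (1S)-2-[(1R,4S,5R,7R)-4-(tert-butyldimethylsilyloxy)-7-methyl-2-methylidene-6-oxobicyclo[3.1.1]heptan-7-yl]-1-[(2R)-3,3-dimethyloxiran-2-yl]ethyl 2-methylpropanoate, via epoxy alcohol 13 (not isolated)
Conditions: VO(acac)2 (2 mol %), tBuOOH (1.05 equiv), PhMe, 0 °C; then 12, Et3N, DMAP, 0 °C to rt
Reagents that add atoms: tert-butyl hydroperoxide, CC(C)(C)OO
Why: Hydroxyl-directed epoxidation with in situ acylation: the vanadium alkoxide of the C8 alcohol delivers oxygen to the alkene face on which the hydroxyl sits in the A(1,3)-minimised rotamer, which forms the C7–O bond with threo (7,8-trans) induction (about 6:1 or better, minor isomer removed by chromatography), spares the cyclobutanone and the 1,1-disubstituted alkene, and the anhydride then esterifies C8–OH.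

Step 9
Reactants: 14 epoxy ester ketone
Product: 15 N-tosylhydrazone of 14 at the cyclobutanone carbon (C=N geometry not defined)
Conditions: TsNHNH2, 4 Å sieves, THF, 40 °C
Reagents that add atoms: p-toluenesulfonohydrazide, Cc1ccc(cc1)S(=O)(=O)NN
Why: Condensation of the strained and therefore electrophilic cyclobutanone with the sulfonyl hydrazide forms the C5=N bond under neutral conditions that spare the epoxide; no stereocentre changes.

Step 10
Reactants: 15 epoxy tosylhydrazone
Product: 18 (1S,4R,5S,7S,8S,10R,11R)-1-(tert-butyldimethylsilyloxy)-7-hydroxy-3-methylidenelongipinan-8-yl 2-methylpropanoate, via tricyclic tosylhydrazine 16 (not isolated), via tricyclic diazene 17 (not isolated)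
Conditions: Cp2TiCl2 (20 mol %), Mn, 2,4,6-collidine·HCl, THF, rt, slow addition of 15; then NaOAc, EtOH, 70 °C
Reagents that add atoms: none
Why: Proposed new method: Cp2TiCl (trivalent titanium, made in the flask from Cp2TiCl2 and Mn) cleaves the tertiary C6–O bond of the epoxide homolytically while C7–O stays intact as a titanium alkoxide; the tertiary C6 radical, held under the cyclobutane by the C9 arm, adds to the strained C5=N carbon from the only reachable face (formally 7-exo, in geometry like a 6-exo closure because C5 and C10 are only about 2.1 Å apart), a second Cp2TiCl reduces the hydrazinyl radical and collidinium chloride protonates the Ti–O and Ti–N bonds to turn the catalyst over; warming with NaOAc expels sulfinate and the diazene loses N2, which leaves H on C5 on the face of the six-membered ring, so the tether sets C5 and C7 and C8 are untouched; the closest known chemistry is titanocene-catalysed reductive epoxide opening with radical cyclisation onto C=C, C=O or C≡N acceptors, addition of tertiary alkyl radicals to sulfonylhydrazones in olefin hydromethylation, and the acetate-induced fragmentation of tosylhydrazines to alkanes, but an epoxide-derived radical has not been joined to a hydrazone acceptor with traceless loss of nitrogen.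

Step 11
Reactants: 18 tricyclic C7 alcohol; 19 angelic acid [(Z)-2-methylbut-2-enoic acid]
Product: 20 (1S,4R,5S,7S,8S,10R,11R)-1-(tert-butyldimethylsilyloxy)-8-isobutyryloxy-3-methylidenelongipinan-7-yl (Z)-2-methylbut-2-enoate
Conditions: 19, 2,4,6-Cl3C6H2COCl, Et3N, PhMe, rt; then 18, 80 °C (no DMAP)
Reagents that add atoms: none
Why: Yamaguchi-type mixed anhydride esterification run without DMAP is the known way to acylate hindered alcohols with angelic acid without Z to E isomerisation; C7 keeps its configuration because only the O–H bond reacts.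

Step 12
Reactants: 20 silyl-protected diester
Product: 23 (4R,5S,7S,8S,10R,11R)-7-angeloyloxy-8-isobutyryloxylongipin-2-en-1-one (target), via C1 alcohol 21 (not isolated), via deconjugated ketone 22 (not isolated)
Conditions: HF·pyridine, THF, 0 °C to rt; crude: Dess–Martin periodinane, CH2Cl2, rt; then DBU (10 mol %), rt
Reagents that add atoms: none
Why: Desilylation, Dess–Martin oxidation of the C1 carbinol (its stereocentre has done its work) and base-catalysed migration of the exocyclic alkene into conjugation give the thermodynamically preferred 3-methyl enone; the bridgehead centres C4 and C11 cannot epimerise.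

## Compound list
1 | 3-methylbut-2-enal (prenal) | CC(C)=CC=O | starting material
2 | (E)-tert-butyl(dimethyl)[(3-methylbuta-1,3-dien-1-yl)oxy]silane | C=C(C)/C=C/O[Si](C)(C)C(C)(C)C | intermediate
3 | (2E,5S)-5-hydroxy-3,7-dimethylocta-2,6-dienal | CC(C)=C[C@@H](O)C/C(C)=C/C=O | intermediate
4 | (2E,5S)-3,7-dimethyl-5-(triethylsilyloxy)octa-2,6-dienal | CC(C)=C[C@@H](O[Si](CC)(CC)CC)C/C(C)=C/C=O | intermediate
5 | (2E,5S,6E,9S)-5-hydroxy-3,7,11-trimethyl-9-(triethylsilyloxy)dodeca-2,6,10-trienal | CC(C)=C[C@@H](O[Si](CC)(CC)CC)C/C(C)=C/[C@@H](O)C/C(C)=C/C=O | intermediate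
6 | 5-O-TBS ether of 5 | CC(C)=C[C@@H](O[Si](CC)(CC)CC)C/C(C)=C/[C@@H](O[Si](C)(C)C(C)(C)C)C/C(C)=C/C=O | intermediate
7 | trienoic acid from 6 | CC(C)=C[C@@H](O[Si](CC)(CC)CC)C/C(C)=C/[C@@H](O[Si](C)(C)C(C)(C)C)C/C(C)=C/C(=O)O | intermediate
8 | acid chloride of 7 | CC(C)=C[C@@H](O[Si](CC)(CC)CC)C/C(C)=C/[C@@H](O[Si](C)(C)C(C)(C)C)C/C(C)=C/C(=O)Cl | intermediate
9 | 3-methylidene vinylketene from 8 | CC(C)=C[C@@H](O[Si](CC)(CC)CC)C/C(C)=C/[C@@H](O[Si](C)(C)C(C)(C)C)CC(=C)C=C=O | intermediate
10 | TES-protected bicyclo[3.1.1]heptan-6-one cycloadduct | O=C1[C@@H]2C(=C)C[C@H](O[Si](C)(C)C(C)(C)C)[C@H]1[C@]2(C)C[C@H](O[Si](CC)(CC)CC)C=C(C)C | intermediate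
11 | bicyclic hydroxy ketone (free C8–OH) | O=C1[C@@H]2C(=C)C[C@H](O[Si](C)(C)C(C)(C)C)[C@H]1[C@]2(C)C[C@H](O)C=C(C)C | intermediate
12 | isobutyric anhydride | CC(C)C(=O)OC(=O)C(C)C | starting material
13 | threo epoxy alcohol | O=C1[C@@H]2C(=C)C[C@H](O[Si](C)(C)C(C)(C)C)[C@H]1[C@]2(C)C[C@H](O)[C@H]3OC3(C)C | intermediate
14 | epoxy isobutyrate ketone | O=C1[C@@H]2C(=C)C[C@H](O[Si](C)(C)C(C)(C)C)[C@H]1[C@]2(C)C[C@H](OC(=O)C(C)C)[C@H]3OC3(C)C | intermediate
15 | N-tosylhydrazone of 14 | Cc1ccc(cc1)S(=O)(=O)NN=C2[C@@H]3C(=C)C[C@H](O[Si](C)(C)C(C)(C)C)[C@H]2[C@]3(C)C[C@H](OC(=O)C(C)C)[C@H]4OC4(C)C | intermediate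
16 | tricyclic N'-tosylhydrazine (N on C5, on the face of the six-membered ring) | O[C@@H]1[C@@H](OC(=O)C(C)C)C[C@@]2(C)[C@@H]3[C@@H](O[Si](C)(C)C(C)(C)C)CC(=C)[C@H]2[C@]3(NNS(=O)(=O)c4ccc(C)cc4)C1(C)C | intermediate
17 | tricyclic C5 diazene | O[C@@H]1[C@@H](OC(=O)C(C)C)C[C@@]2(C)[C@@H]3[C@@H](O[Si](C)(C)C(C)(C)C)CC(=C)[C@H]2[C@]3(N=N)C1(C)C | intermediate
18 | tricyclic C7 alcohol, C8 isobutyrate, C1 OTBS, C3 exocyclic methylene | O[C@@H]1[C@@H](OC(=O)C(C)C)C[C@@]2(C)[C@@H]3[C@@H](O[Si](C)(C)C(C)(C)C)CC(=C)[C@H]2[C@@H]3C1(C)C | intermediate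
19 | angelic acid | C/C=C(/C)C(=O)O | starting material
20 | C7 angelate of 18 | C/C=C(/C)C(=O)O[C@@H]1[C@@H](OC(=O)C(C)C)C[C@@]2(C)[C@@H]3[C@@H](O[Si](C)(C)C(C)(C)C)CC(=C)[C@H]2[C@@H]3C1(C)C | intermediate
21 | C1 alcohol from 20 | C/C=C(/C)C(=O)O[C@@H]1[C@@H](OC(=O)C(C)C)C[C@@]2(C)[C@@H]3[C@@H](O)CC(=C)[C@H]2[C@@H]3C1(C)C | intermediate
22 | C1 ketone with C3 exocyclic methylene | C/C=C(/C)C(=O)O[C@@H]1[C@@H](OC(=O)C(C)C)C[C@@]2(C)[C@@H]3C(=O)CC(=C)[C@H]2[C@@H]3C1(C)C | intermediate
23 | (4R,5S,7S,8S,10R,11R)-7-angeloyloxy-8-isobutyryloxylongipin-2-en-1-one | C/C=C(/C)C(=O)O[C@@H]1[C@@H](OC(=O)C(C)C)C[C@@]2(C)[C@@H]3C(=O)C=C(C)[C@H]2[C@@H]3C1(C)C | target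

Total step count: 12. Longest linear sequence: 12 steps (1 to 23).

## Steps most likely to fail

**Step 10 (the proposed new step).**
- Risk: the tertiary radical may disproportionate to the isopropenyl carbinol, or be reduced, before it reaches the fully substituted C=N carbon.
- Fallback: it sets out from 15 and comes back at 16. MgBr2·OEt2 in Et2O at −20 °C opens the epoxide at the tertiary carbon to give the bromohydrin F8.
- Slow addition of Bu3SnH with AIBN in PhH at 80 °C then abstracts bromine. The same tertiary radical closes onto the sulfonylhydrazone carbon in a conventional tin hydride radical cyclisation onto a C=N acceptor.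
- This gives 16, which is treated with NaOAc in EtOH as in step 10.

**Step 7.**
- Risk: the inductively deactivated, OTBS-flanked alkene may react too slowly with the vinylketene, which then dimerises.
- Fallback: it sets out from 7 and comes back at 10. Kinetic α-protonation of the dienediolate of 7 (LiN(iPr)2, then AcOH, −78 °C) gives the deconjugated acid F5. Pyrrolidine with EDC gives the pyrrolidine amide F6.
- Tf2O with 2,4,6-collidine in 1,2-dichloroethane at 80 °C generates the far more electrophilic keteniminium ion (keteniminium/alkene [2+2]). It closes to the cyclobutaniminium triflate F7.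
- Aqueous NaHCO3 hydrolyses F7 to 10.

**Step 2.**
- Risk: the product enal competes with 1 for the dienolate, and the selectivity with prenal is untested. The same risk, in weaker form, applies to step 4.
- Fallback: it sets out from 1 and comes back at 4. Methyl 3-methylbut-2-enoate is converted with LiN(iPr)2 and TBSCl into the silyl ketene acetal F1.
- F1 adds to 1 under SiCl4 and a chiral bisphosphoramide Lewis base. This is an ester-dienolate vinylogous aldol, so the product is not an electrophile. It gives the hydroxy ester F2.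
- TESCl gives the silyl ether ester F3, iBu2AlH gives the allylic alcohol F4, and MnO2 gives 4.

## Further compounds
F1 | step 2 | tert-butyl[(1-methoxy-3-methylbuta-1,3-dien-1-yl)oxy]dimethylsilane | C=C(C)C=C(OC)O[Si](C)(C)C(C)(C)C
F2 | step 2 | methyl (2E,5S)-5-hydroxy-3,7-dimethylocta-2,6-dienoate | CC(C)=C[C@@H](O)C/C(C)=C/C(=O)OC
F3 | step 2 | methyl (2E,5S)-3,7-dimethyl-5-(triethylsilyloxy)octa-2,6-dienoate | CC(C)=C[C@@H](O[Si](CC)(CC)CC)C/C(C)=C/C(=O)OC
F4 | step 2 | (2E,5S)-3,7-dimethyl-5-(triethylsilyloxy)octa-2,6-dien-1-ol | CC(C)=C[C@@H](O[Si](CC)(CC)CC)C/C(C)=C/CO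
F5 | step 7 | 3-methylidene (deconjugated) isomer of acid 7 | CC(C)=C[C@@H](O[Si](CC)(CC)CC)C/C(C)=C/[C@@H](O[Si](C)(C)C(C)(C)C)CC(=C)CC(=O)O
F6 | step 7 | pyrrolidine amide of F5 | CC(C)=C[C@@H](O[Si](CC)(CC)CC)C/C(C)=C/[C@@H](O[Si](C)(C)C(C)(C)C)CC(=C)CC(=O)N1CCCC1
F7 | step 7 | cyclobutaniminium triflate corresponding to 10 | C1CC[N+](C1)=C2[C@@H]3C(=C)C[C@H](O[Si](C)(C)C(C)(C)C)[C@H]2[C@]3(C)C[C@H](O[Si](CC)(CC)CC)C=C(C)C.[O-]S(=O)(=O)C(F)(F)F
F8 | step 10 | bromohydrin of 15 (C6–Br, C7–OH) | Cc1ccc(cc1)S(=O)(=O)NN=C2[C@@H]3C(=C)C[C@H](O[Si](C)(C)C(C)(C)C)[C@H]2[C@]3(C)C[C@H](OC(=O)C(C)C)[C@@H](O)C(C)(C)Br
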